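## Retrosynthetic overview

1. Target 22 ⇐ ketone 20 (ketone reduction, desilylation) ⇐ keto-aldehyde 16 (catalytic alkenylzinc addition, acetylation).
2. Side-chain bond C5–C2′ and its two stereocentres ⇐ iminium-catalysed Mukaiyama–Michael addition of enol silane 14 to crotonaldehyde.
3. Seven-membered ring ⇐ one-carbon ring expansion (diazoalkane addition, 1,2-shift) of trans-hydrindenone 12, which also delivers the enol silane at the new carbon.
4. Six-membered ring of 12 ⇐ intramolecular enolate allylation of 11; 11 ⇐ three-component coupling on (S)-silyloxycyclopentenone 1, then alkoxide-directed methyl addition.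
5. Ring order: five (bought) → six (step 6) → seven (step 7).

Assumption: the carbinol carbon made in step 1 is carried as an epimer mixture, because it becomes a ketone in step 3.

## Route

Step 1
Reactants: 1 (S)-4-(tert-butyldimethylsilyloxy)cyclopent-2-en-1-one; 2 (2-bromoprop-2-en-1-yl)trimethylsilane; 3 acetaldehyde
Product: 7 (4R,5R)-5-(1-hydroxyethyl)-4-[3-(trimethylsilyl)prop-1-en-2-yl]cyclopent-2-en-1-one, via alkenyllithium 4 (not isolated), via alkenylcopper phosphine complex 5 (not isolated), via silyloxy aldol 6 (not isolated)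
Conditions: 2, t-BuLi (2 equiv), Et2O, −78 °C; CuI, PBu3; 1, −78 °C; 3, −78 °C; NH4Cl; then DBU, CH2Cl2, −20 °C
Reagents that add atoms: none
Why: Noyori-type three-component coupling, in which the organocopper adds anti to the silyloxy group, the enolate is trapped by the aldehyde anti to the new C4 arm (4,5-trans), and DBU then expels silanol (E1cB) to unveil the enone.

Step 2
Reactants: 7 hydroxyethyl cyclopentenone
Product: 8 (1S,4R,5R)-5-(1-hydroxyethyl)-1-methyl-4-[3-(trimethylsilyl)prop-1-en-2-yl]cyclopent-2-en-1-ol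
Conditions: MeTi(OiPr)3 (3 equiv), CH2Cl2, −40 → 0 °C
Reagents that add atoms: methyltitanium triisopropoxide, C[Ti](OC(C)C)(OC(C)C)OC(C)C
Why: Alkoxide-directed 1,2-addition of a titanium methyl reagent: the C5 carbinol exchanges onto titanium and hands CH3 to the ketone face on which that arm sits, so the new tertiary OH ends cis to the C4 arm, and the non-basic reagent leaves the acidic C4–H alone.

Step 3
Reactants: 8 cyclopentene diol
Product: 9 1-[(1S,2S,5R)-2-hydroxy-2-methyl-5-[3-(trimethylsilyl)prop-1-en-2-yl]cyclopent-3-en-1-yl]ethan-1-one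
Conditions: Dess–Martin periodinane, pyridine, CH2Cl2, 0 °C
Reagents that add atoms: none
Why: Dess–Martin oxidation touches only the secondary carbinol (both epimers converge on one methyl ketone), while the tertiary allylic alcohol cannot be oxidised.

Step 4
Reactants: 9 hydroxy methyl ketone
Product: 10 1-[(1S,2S,5R)-2-methyl-2-(triethylsilyloxy)-5-[3-(trimethylsilyl)prop-1-en-2-yl]cyclopent-3-en-1-yl]ethan-1-one
Conditions: TESOTf, 2,6-lutidine, CH2Cl2, −78 °C
Reagents that add atoms: triethylsilyl trifluoromethanesulfonate, CC[Si](CC)(CC)OS(=O)(=O)C(F)(F)F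
Why: Silylation of the tertiary alcohol blocks retro-aldol cleavage in the base and Lewis-acid steps that follow.

Step 5
Reactants: 10 silyl ether allylsilane
Product: 11 1-[(1S,2S,5R)-5-(3-bromoprop-1-en-2-yl)-2-methyl-2-(triethylsilyloxy)cyclopent-3-en-1-yl]ethan-1-one
Conditions: NBS, CH2Cl2, −78 → −40 °C
Reagents that add atoms: N-bromosuccinimide, O=C1CCC(=O)N1Br
Why: Bromodesilylation (SE2′) of the allylsilane, in which Br+ adds to the CH2 terminus and silicon leaves, gives the 2-substituted allyl bromide and spares the less nucleophilic ring alkene.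

Step 6
Reactants: 11 allyl bromide methyl ketone
Product: 12 (3S,3aS,7aR)-3-methyl-7-methylidene-3-(triethylsilyloxy)-3,3a,5,6,7,7a-hexahydro-4H-inden-4-one
Conditions: KN(SiMe3)2 (1.05 equiv), THF, −78 → −40 °C, slow addition of 11
Reagents that add atoms: none
Why: Kinetic deprotonation of the methyl ketone and 6-(enolendo)-exo-tet C-allylation (SN2 and SN2′ give the same product) close the six-membered ring without touching a stereocentre, so the trans ring fusion set in step 1 is kept.

Step 7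
Reactants: 12 trans-hydrindenone
Product: 14 (3S,3aR,8aR)-3-methyl-8-methylidene-3-(triethylsilyloxy)-4-(trimethylsilyloxy)-3,3a,6,7,8,8a-hexahydroazulene, via C-silyl ketone 13 (not isolated)
Conditions: TMSCHN2 (1.5 equiv), Sc(OTf)3 (10 mol%), toluene, −40 → 0 °C; then 70 °C; filtration through basic alumina
Reagents that add atoms: (trimethylsilyl)diazomethane, C[Si](C)(C)C=[N+]=[N-]
Why: Lewis-acid-catalysed diazoalkane homologation (Tiffeneau–Demjanov-type 1,2-shift), in which the less substituted CH2 rather than the ring-fusion CH migrates with loss of N2 to give the seven-membered ring, and a 1,3-Brook shift then turns the C-silyl ketone into the enol silane of the new carbon only.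

Step 8
Reactants: 14 enol silane; 15 (E)-but-2-enal
Product: 16 (3S,3aS,5S,8aR)-3-methyl-8-methylidene-5-[(2R)-4-oxobutan-2-yl]-3-(triethylsilyloxy)-3,3a,5,6,7,8a-hexahydroazulen-4(8H)-one
Conditions: (2S,5S)-5-benzyl-2-tert-butyl-3-methylimidazolidin-4-one·2,4-dinitrobenzoic acid (20 mol%), 15 (3 equiv), H2O (2 equiv), CH2Cl2, −40 °C
Reagents that add atoms: water, O
Why: Proposed new method: iminium-catalysed Mukaiyama–Michael addition of a trisubstituted, ring-fused cycloheptenyl enol silane to crotonaldehyde that sets two adjacent stereocentres, in which the second-generation imidazolidinone forms the E-iminium and its benzyl group leaves only the Re face of C-β open (the enantiomer that gives (R)-3-substituted butanals with carbon π-nucleophiles, here 2R in the side chain), the enol silane reacts through an open transition state on its face anti to the cyclopentene carbon C3 at the ring fusion (5S), and water takes up the silicon; the closest known reaction type is the imidazolidinone-catalysed Mukaiyama–Michael addition of silyloxyfurans and simple ketone enol silanes to enals.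

Step 9
Reactants: 16 keto aldehyde; 17 (2-methylprop-1-en-1-yl)magnesium bromide
Product: 19 (3S,3aS,5S,8aR)-5-[(2R,4R)-4-hydroxy-6-methylhept-5-en-2-yl]-3-methyl-8-methylidene-3-(triethylsilyloxy)-3,3a,5,6,7,8a-hexahydroazulen-4(8H)-one, via dialkenylzinc 18 (not isolated)
Conditions: 17 (2.4 equiv), ZnCl2 (1.2 equiv), THF then toluene; N,N,N′,N′-tetraethylethylenediamine; (−)-3-exo-morpholinoisoborneol [(−)-MIB] (10 mol%); 16, 0 °C
Reagents that add atoms: none
Why: Amino-alcohol-catalysed asymmetric alkenylzinc addition, in which the zinc reagent adds only to the aldehyde (the ketone is untouched) and (−)-MIB, the enantiomer that gives Si-face addition, sets the (R)-allylic carbinol under catalyst control.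

Step 10
Reactants: 19 allylic alcohol
Product: 20 (4R,6R)-2-methyl-6-[(3S,3aS,5S,8aR)-3-methyl-8-methylidene-4-oxo-3-(triethylsilyloxy)-3,3a,4,5,6,7,8,8a-octahydroazulen-5-yl]hept-2-en-4-yl acetate
Conditions: Ac2O, pyridine, DMAP (cat.), CH2Cl2, 0 °C
Reagents that add atoms: acetic anhydride, CC(=O)OC(C)=O
Why: DMAP-catalysed acetylation of the only free hydroxyl, with no change at any stereocentre.

Step 11
Reactants: 20 keto acetate
Product: 21 (4R,6R)-6-[(3S,3aR,4R,5S,8aR)-4-hydroxy-3-methyl-8-methylidene-3-(triethylsilyloxy)-3,3a,4,5,6,7,8,8a-octahydroazulen-5-yl]-2-methylhept-2-en-4-yl acetate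
Conditions: NaBH4, CeCl3·7H2O, MeOH, −40 °C
Reagents that add atoms: none
Why: Luche reduction, in which the small hydride attacks the C4 ketone from the face opposite the pseudo-axial C5 side chain to give the 4-OH cis to that chain, while the acetate survives at low temperature.

Step 12
Reactants: 21 silyl ether of the target
Product: 22 target CNP0209568.3
Conditions: HF·pyridine, pyridine, THF, 0 °C
Reagents that add atoms: none
Why: Buffered fluoride desilylation frees the tertiary allylic alcohol without ionising it or cleaving the allylic acetate.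

## Compound list

1 | (S)-4-(tert-butyldimethylsilyloxy)cyclopent-2-en-1-one | O=C1C=C[C@@H](O[Si](C)(C)C(C)(C)C)C1 | starting material
2 | (2-bromoprop-2-en-1-yl)trimethylsilane | C=C(Br)C[Si](C)(C)C | starting material
3 | acetaldehyde | CC=O | starting material
4 | [3-(trimethylsilyl)prop-1-en-2-yl]lithium (not isolated) | [Li]C(=C)C[Si](C)(C)C | intermediate
5 | [3-(trimethylsilyl)prop-1-en-2-yl]copper tributylphosphine complex (not isolated) | CCCC[P+](CCCC)(CCCC)[Cu-]C(=C)C[Si](C)(C)C | intermediate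
6 | (2R,3R,4S)-4-(tert-butyldimethylsilyloxy)-2-(1-hydroxyethyl)-3-[3-(trimethylsilyl)prop-1-en-2-yl]cyclopentan-1-one, ring substituents all-trans, carbinol epimers (not isolated) | O=C1C[C@H](O[Si](C)(C)C(C)(C)C)[C@@H](C(=C)C[Si](C)(C)C)[C@@H]1C(C)O | intermediate
7 | (4R,5R)-5-(1-hydroxyethyl)-4-[3-(trimethylsilyl)prop-1-en-2-yl]cyclopent-2-en-1-one, 4,5-trans, carbinol epimers | O=C1C=C[C@@H](C(=C)C[Si](C)(C)C)[C@@H]1C(C)O | intermediate
8 | (1S,4R,5R)-5-(1-hydroxyethyl)-1-methyl-4-[3-(trimethylsilyl)prop-1-en-2-yl]cyclopent-2-en-1-ol, 1-OH cis to the C4 arm and trans to the C5 arm | C[C@]1(O)C=C[C@@H](C(=C)C[Si](C)(C)C)[C@@H]1C(C)O | intermediate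
9 | 1-[(1S,2S,5R)-2-hydroxy-2-methyl-5-[3-(trimethylsilyl)prop-1-en-2-yl]cyclopent-3-en-1-yl]ethan-1-one | C[C@]1(O)C=C[C@@H](C(=C)C[Si](C)(C)C)[C@@H]1C(C)=O | intermediate
10 | 1-[(1S,2S,5R)-2-methyl-2-(triethylsilyloxy)-5-[3-(trimethylsilyl)prop-1-en-2-yl]cyclopent-3-en-1-yl]ethan-1-one | C[C@]1(O[Si](CC)(CC)CC)C=C[C@@H](C(=C)C[Si](C)(C)C)[C@@H]1C(C)=O | intermediate
11 | 1-[(1S,2S,5R)-5-(3-bromoprop-1-en-2-yl)-2-methyl-2-(triethylsilyloxy)cyclopent-3-en-1-yl]ethan-1-one | C[C@]1(O[Si](CC)(CC)CC)C=C[C@@H](C(=C)CBr)[C@@H]1C(C)=O | intermediate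
12 | (3S,3aS,7aR)-3-methyl-7-methylidene-3-(triethylsilyloxy)-3,3a,5,6,7,7a-hexahydro-4H-inden-4-one, trans ring fusion | C[C@]1(O[Si](CC)(CC)CC)C=C[C@H]2C(=C)CCC(=O)[C@H]12 | intermediate
13 | (3S,3aS,8aR)-3-methyl-8-methylidene-3-(triethylsilyloxy)-5-(trimethylsilyl)-3,3a,5,6,7,8a-hexahydroazulen-4(8H)-one, C5 epimers (not isolated) | C[C@]1(O[Si](CC)(CC)CC)C=C[C@H]2C(=C)CCC([Si](C)(C)C)C(=O)[C@H]12 | intermediate
14 | (3S,3aR,8aR)-3-methyl-8-methylidene-3-(triethylsilyloxy)-4-(trimethylsilyloxy)-3,3a,6,7,8,8a-hexahydroazulene | C[C@]1(O[Si](CC)(CC)CC)C=C[C@H]2C(=C)CCC=C(O[Si](C)(C)C)[C@H]12 | intermediate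
15 | (E)-but-2-enal (crotonaldehyde) | C/C=C/C=O | starting material
16 | (3S,3aS,5S,8aR)-3-methyl-8-methylidene-5-[(2R)-4-oxobutan-2-yl]-3-(triethylsilyloxy)-3,3a,5,6,7,8a-hexahydroazulen-4(8H)-one | C=C1CC[C@@H]([C@H](C)CC=O)C(=O)[C@H]2[C@H]1C=C[C@]2(C)O[Si](CC)(CC)CC | intermediate
17 | (2-methylprop-1-en-1-yl)magnesium bromide, Me2C=CHMgBr | CC(C)=C[Mg]Br | starting material
18 | bis(2-methylprop-1-en-1-yl)zinc, (Me2C=CH)2Zn (not isolated) | CC(C)=C[Zn]C=C(C)C | intermediate
19 | (3S,3aS,5S,8aR)-5-[(2R,4R)-4-hydroxy-6-methylhept-5-en-2-yl]-3-methyl-8-methylidene-3-(triethylsilyloxy)-3,3a,5,6,7,8a-hexahydroazulen-4(8H)-one | C=C1CC[C@@H]([C@H](C)C[C@H](C=C(C)C)O)C(=O)[C@H]2[C@H]1C=C[C@]2(C)O[Si](CC)(CC)CC | intermediate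
20 | (4R,6R)-2-methyl-6-[(3S,3aS,5S,8aR)-3-methyl-8-methylidene-4-oxo-3-(triethylsilyloxy)-3,3a,4,5,6,7,8,8a-octahydroazulen-5-yl]hept-2-en-4-yl acetate | C=C1CC[C@@H]([C@H](C)C[C@H](C=C(C)C)OC(C)=O)C(=O)[C@H]2[C@H]1C=C[C@]2(C)O[Si](CC)(CC)CC | intermediate
21 | (4R,6R)-6-[(3S,3aR,4R,5S,8aR)-4-hydroxy-3-methyl-8-methylidene-3-(triethylsilyloxy)-3,3a,4,5,6,7,8,8a-octahydroazulen-5-yl]-2-methylhept-2-en-4-yl acetate | C=C1CC[C@@H]([C@H](C)C[C@H](C=C(C)C)OC(C)=O)[C@@H](O)[C@H]2[C@H]1C=C[C@]2(C)O[Si](CC)(CC)CC | intermediate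
22 | CNP0209568.3, (4R,6R)-6-[(3S,3aR,4R,5S,8aR)-3,4-dihydroxy-3-methyl-8-methylidene-3,3a,4,5,6,7,8,8a-octahydroazulen-5-yl]-2-methylhept-2-en-4-yl acetate | C=C1CC[C@@H]([C@H](C)C[C@H](C=C(C)C)OC(C)=O)[C@@H](O)[C@H]2[C@H]1C=C[C@]2(C)O | target

## Step count and risks

Total step count: 12. Longest linear sequence: 12 (fully linear from 1).

The three steps most likely to fail:

**Step 2 (face of methyl delivery).** If the methyl is not delivered from the alkoxide and instead enters anti to the C5 arm, the C1 epimer of 8 forms. The fallback sets out from 7 and comes back at 8; it builds the carbinol by an oxidative transposition, epoxidation and Wharton sequence in which oxygen, not carbon, enters from the open face. The carbinol of 7 is silylated (TESCl, imidazole) to the triethylsilyl ether F1. MeMgBr/CeCl3 then gives the tertiary allylic alcohol F2, and either C1 epimer serves. Pyridinium chlorochromate, [C5H5NH][CrO3Cl], with NaOAc (Babler–Dauben oxidative transposition) gives the 3-methylcyclopentenone F3. H2O2/NaOH epoxidises it anti to the neighbouring silyloxyethyl arm to give the epoxy ketone F4. Wharton transposition (N2H4·H2O, AcOH, MeOH) opens F4 to the tertiary allylic alcohol F5 with the oxygen retained on the required face. TBAF then frees the carbinol to give 8.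

**Step 8 (the proposed new Mukaiyama–Michael addition).** Reactivity of the hindered enol silane and the syn/anti relationship between C5 and C2′ are both unproven. The fallback sets out from 14 and comes back at 16 using known chemistry. Iridium-catalysed branched-selective allylic alkylation of the enol silane ([Ir(cod)Cl]2, chiral phosphoramidite, (E)-but-2-enyl methyl carbonate, CsF, ZnF2, THF) gives the but-3-en-2-yl ketone F6, with the methyl-bearing centre set by the ligand. Aldehyde-selective Wacker oxidation of the terminal vinyl group (PdCl2(PhCN)2, CuCl2, AgNO2, O2, t-BuOH/MeNO2) then gives 16.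

**Step 11 (face of ketone reduction).** The ketone is flanked by two substituted carbons, so hydride may enter from the side-chain face. The fallback sets out from 20 and comes back at 21. If the reduction gives the 4-epimeric alcohol F7, it is kept and inverted. Mitsunobu reaction with chloroacetic acid (PPh3, DIAD, toluene) gives the inverted chloroacetate F8. Selective methanolysis of the chloroacetate in the presence of the acetate (K2CO3 cat., MeOH, −10 °C) then gives 21.

## Further compounds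

F1 | step 2 | (4R,5R)-5-[1-(triethylsilyloxy)ethyl]-4-[3-(trimethylsilyl)prop-1-en-2-yl]cyclopent-2-en-1-one | O=C1C=C[C@@H](C(=C)C[Si](C)(C)C)[C@@H]1C(C)O[Si](CC)(CC)CC
F2 | step 2 | (4R,5R)-1-methyl-5-[1-(triethylsilyloxy)ethyl]-4-[3-(trimethylsilyl)prop-1-en-2-yl]cyclopent-2-en-1-ol, C1 epimers | CC1(O)C=C[C@@H](C(=C)C[Si](C)(C)C)[C@@H]1C(C)O[Si](CC)(CC)CC
F3 | step 2 | (4S,5R)-3-methyl-4-[1-(triethylsilyloxy)ethyl]-5-[3-(trimethylsilyl)prop-1-en-2-yl]cyclopent-2-en-1-one | CC1=CC(=O)[C@@H](C(=C)C[Si](C)(C)C)[C@@H]1C(C)O[Si](CC)(CC)CC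
F4 | step 2 | 5-methyl-4-[1-(triethylsilyloxy)ethyl]-3-[3-(trimethylsilyl)prop-1-en-2-yl]-6-oxabicyclo[3.1.0]hexan-2-one, oxirane oxygen trans to the C4 arm | C[C@]12O[C@H]1C(=O)[C@@H](C(=C)C[Si](C)(C)C)[C@@H]2C(C)O[Si](CC)(CC)CC
F5 | step 2 | (1S,4R,5R)-1-methyl-5-[1-(triethylsilyloxy)ethyl]-4-[3-(trimethylsilyl)prop-1-en-2-yl]cyclopent-2-en-1-ol | C[C@]1(O)C=C[C@@H](C(=C)C[Si](C)(C)C)[C@@H]1C(C)O[Si](CC)(CC)CC
F6 | step 8 | (3S,3aS,5S,8aR)-5-[(2R)-but-3-en-2-yl]-3-methyl-8-methylidene-3-(triethylsilyloxy)-3,3a,5,6,7,8a-hexahydroazulen-4(8H)-one | C=C1CC[C@@H]([C@H](C)C=C)C(=O)[C@H]2[C@H]1C=C[C@]2(C)O[Si](CC)(CC)CC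
F7 | step 11 | (4R,6R)-6-[(3S,3aR,4S,5S,8aR)-4-hydroxy-3-methyl-8-methylidene-3-(triethylsilyloxy)-3,3a,4,5,6,7,8,8a-octahydroazulen-5-yl]-2-methylhept-2-en-4-yl acetate | C=C1CC[C@@H]([C@H](C)C[C@H](C=C(C)C)OC(C)=O)[C@H](O)[C@H]2[C@H]1C=C[C@]2(C)O[Si](CC)(CC)CC
F8 | step 11 | (3S,3aR,4R,5S,8aR)-5-[(2R,4R)-4-acetoxy-6-methylhept-5-en-2-yl]-3-methyl-8-methylidene-3-(triethylsilyloxy)-3,3a,4,5,6,7,8,8a-octahydroazulen-4-yl chloroacetate | C=C1CC[C@@H]([C@H](C)C[C@H](C=C(C)C)OC(C)=O)[C@@H](OC(=O)CCl)[C@H]2[C@H]1C=C[C@]2(C)O[Si](CC)(CC)CC
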